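**Strategy.** The oxolane (O1, C2 aryl-bearing, C3 hydroxymethyl-bearing, C4 aroyl-bearing, C5 methylene) is cut through O1–C2 and C3–C4. This gives a C2–C3 enal, 3,4-dimethoxycinnamaldehyde (hydroxymethyl carbon as CHO), and an O1–C5–C4 α-hydroxy ketone, ethyl hydroxypyruvate (aroyl carbon as ester). The feature exploited is that O1 sits β to the hydroxymethyl carbon while C4 carries an acyl carbon next to the O1–C5 unit. One amine-catalysed oxa-Michael/aldol cascade forms both bonds and sets C2; dehydration gives a 2,5-dihydrofuran. C2 then relays C3 and C4 in a single hydrogenation (all-cis), and the derived cis-fused lactone accepts the trimethoxyphenyl group.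

Key step: step 2

Remark on locants: the discussion uses O1, C2 (ArCH), C3 (CH–CH2OH), C4 (CH–C(=O)Ar'), C5 (OCH2); the names in the compound list follow systematic numbering.
Remark on the chemistry: the target γ-hydroxy ketone is in ring–chain equilibrium with its bicyclic hemiketal; the open form drawn is taken as the target.

**Route**

Step 1
Reactants: 1 ethyl bromopyruvate
Product: 3 ethyl 3-hydroxy-2-oxopropanoate, via formate ester 2 (not isolated)
Conditions: HCO2Na, EtOH, 60 °C
Reagents that add atoms: sodium formate, [Na+].[O-]C=O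
Why: The bromide next to the keto ester is displaced by formate (SN2) and the labile formate ester is transesterified by the solvent ethanol, the usual formate route from α-halo ketones to α-hydroxy ketones; no stereocenter is formed.

Step 2
Reactants: 3 ethyl 3-hydroxy-2-oxopropanoate; 4 (E)-3-(3,4-dimethoxyphenyl)prop-2-enal
Product: 7 ethyl (5S)-5-(3,4-dimethoxyphenyl)-4-formyl-2,5-dihydrofuran-3-carboxylate, via aldol adduct 5 (not isolated), via tertiary mesylate 6 (not isolated)
Conditions: (R)-α,α-diphenylprolinol trimethylsilyl ether (20 mol %), PhCO2H (20 mol %), CHCl3, rt; then MsCl, Et3N, 0 °C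
Reagents that add atoms: none
Why: The amine converts 4 into an (E)-iminium ion, the hydroxyl oxygen of 3 adds to its β-carbon (oxa-Michael, O1–C2), the resulting enamine attacks the adjacent α-keto ester carbonyl (intramolecular aldol, C3–C4) to give 5 after hydrolysis, and sulfene-type mesylation of the tertiary alcohol followed by E1cB loss of mesylate α to the aldehyde should give 7. The closest known reaction type is the amine-catalysed domino oxa-Michael/aldol reaction of α-hydroxy ketones such as dihydroxyacetone with enals, together with its thia-Michael/aldol counterpart. The oxolane ring closes in the aldol event as a 5-exo-trig attack of the enamine carbon on the ketone. C2 is set by the catalyst, whose CPh2OTMS group shields one face of the iminium ion so that oxygen adds to the other; the (R)-catalyst is chosen because the accepted shielding model predicts the required sense at C2, and the centres formed at C3 and C4 are transient and erased by the dehydration. The step needs 1,4- over 1,2-addition of the alcohol and cross- over self-aldol reaction; hemiacetal formation is reversible and unproductive, whereas the oxa-Michael adduct should be drained by ring closure onto the only strongly electrophilic carbonyl placed five atoms from the enamine carbon. The cold, brief base treatment is chosen to avoid migration of the C3=C4 bond and loss of configuration at C2.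

Step 3
Reactants: 7 ethyl (5S)-5-(3,4-dimethoxyphenyl)-4-formyl-2,5-dihydrofuran-3-carboxylate
Product: 8 ethyl (5S)-5-(3,4-dimethoxyphenyl)-4-(hydroxymethyl)-2,5-dihydrofuran-3-carboxylate
Conditions: NaBH4, CeCl3·7H2O, MeOH, −40 °C; neutral work-up
Reagents that add atoms: none
Why: Luche reduction should reduce the cerium-activated aldehyde 1,2 faster than the ester or either conjugate position reacts; no stereocenter is formed and C2 is untouched.

Step 4
Reactants: 8 ethyl (5S)-5-(3,4-dimethoxyphenyl)-4-(hydroxymethyl)-2,5-dihydrofuran-3-carboxylate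
Product: 10 (3aR,4R,6aR)-4-(3,4-dimethoxyphenyl)tetrahydro-1H,3H-furo[3,4-c]furan-1-one, via all-cis hydroxy ester 9 (not isolated)
Conditions: H2 (1 atm), [Ir(cod)(PCy3)(py)]PF6 (5 mol %), CH2Cl2, 0 °C to rt; then PPTS (cat.), 40 °C
Reagents that add atoms: none
Why: Hydroxyl-directed homogeneous hydrogenation of the tetrasubstituted C3=C4 bond should deliver both hydrogens syn from the face opposite the C2 aryl group, so that CH2OH at C3 and CO2Et at C4 end up cis to each other and to the aryl group (substrate control from C2), and the cis γ-hydroxy ester then lactonises under mild acid.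

Step 5
Reactants: 10 (3aR,4R,6aR)-4-(3,4-dimethoxyphenyl)tetrahydro-1H,3H-furo[3,4-c]furan-1-one; 11 5-bromo-1,2,3-trimethoxybenzene
Product: 14 [(3R,4R,5R)-5-(3,4-dimethoxyphenyl)-4-(hydroxymethyl)oxolan-3-yl](3,4,5-trimethoxyphenyl)methanone, via (3,4,5-trimethoxyphenyl)lithium 12 (not isolated), via lithium hemiketal alkoxide 13 (not isolated)
Conditions: 11, n-BuLi, THF, −78 °C; then 10, −78 °C; sat. aq NH4Cl at −78 °C, then rt
Reagents that add atoms: none
Why: Bromine–lithium exchange gives the aryllithium, which should add once to the γ-lactone carbonyl because the tetrahedral lithium alkoxide persists at −78 °C and opens to the γ-hydroxy aryl ketone only on the buffered quench (organolithium addition to a lactone); no stereocenter is formed, and the cis ring fusion protects C4 until the quench.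

**Compound list**

1 | ethyl bromopyruvate (ethyl 3-bromo-2-oxopropanoate) | CCOC(=O)C(=O)CBr | starting material
2 | ethyl 3-(formyloxy)-2-oxopropanoate | CCOC(=O)C(=O)COC=O | intermediate
3 | ethyl 3-hydroxy-2-oxopropanoate (ethyl hydroxypyruvate) | CCOC(=O)C(=O)CO | intermediate
4 | (E)-3-(3,4-dimethoxyphenyl)prop-2-enal | COc1ccc(/C=C/C=O)cc1OC | starting material
5 | ethyl (5R)-5-(3,4-dimethoxyphenyl)-4-formyl-3-hydroxyoxolane-3-carboxylate (configuration at C3 and C4 left open, both erased in the dehydration) | COc1ccc([C@@H]2OCC(O)(C(=O)OCC)C2C=O)cc1OC | intermediate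
6 | ethyl (5R)-5-(3,4-dimethoxyphenyl)-4-formyl-3-(methanesulfonyloxy)oxolane-3-carboxylate | COc1ccc([C@@H]2OCC(OS(C)(=O)=O)(C(=O)OCC)C2C=O)cc1OC | intermediate
7 | ethyl (5S)-5-(3,4-dimethoxyphenyl)-4-formyl-2,5-dihydrofuran-3-carboxylate | COc1ccc([C@@H]2OCC(C(=O)OCC)=C2C=O)cc1OC | intermediate
8 | ethyl (5S)-5-(3,4-dimethoxyphenyl)-4-(hydroxymethyl)-2,5-dihydrofuran-3-carboxylate | COc1ccc([C@@H]2OCC(C(=O)OCC)=C2CO)cc1OC | intermediate
9 | ethyl (3R,4R,5R)-5-(3,4-dimethoxyphenyl)-4-(hydroxymethyl)oxolane-3-carboxylate | COc1ccc([C@@H]2OC[C@H](C(=O)OCC)[C@@H]2CO)cc1OC | intermediate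
10 | (3aR,4R,6aR)-4-(3,4-dimethoxyphenyl)tetrahydro-1H,3H-furo[3,4-c]furan-1-one | COc1ccc([C@@H]2OC[C@@H]3C(=O)OC[C@H]23)cc1OC | intermediate
11 | 5-bromo-1,2,3-trimethoxybenzene | COc1cc(Br)cc(OC)c1OC | starting material
12 | (3,4,5-trimethoxyphenyl)lithium | [Li]c1cc(OC)c(OC)c(OC)c1 | intermediate
13 | lithium (3aR,4R,6aR)-4-(3,4-dimethoxyphenyl)-1-(3,4,5-trimethoxyphenyl)tetrahydro-1H,3H-furo[3,4-c]furan-1-olate (configuration at C1 left open) | COc1ccc([C@@H]2OC[C@@H]3C([O-])(c4cc(OC)c(OC)c(OC)c4)OC[C@H]23)cc1OC.[Li+] | intermediate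
14 | [(3R,4R,5R)-5-(3,4-dimethoxyphenyl)-4-(hydroxymethyl)oxolan-3-yl](3,4,5-trimethoxyphenyl)methanone | COc1ccc([C@@H]2OC[C@H](C(=O)c3cc(OC)c(OC)c(OC)c3)[C@@H]2CO)cc1OC | target

**Count and risks**

Total step count: 5. Longest linear sequence: 5 steps (1 → 3 → 7 → 8 → 10 → 14).

Steps most likely to fail:

Step 2. The enolisable hydroxy keto ester 3 may self-condense or isomerise under amine catalysis, and the oxa-Michael addition may revert before the aldol closure; both would lower conversion and the enantiomeric purity at C2. Fallback (sets out from 4, comes back at 7): the two bond formations are separated and the ketone is unveiled only after the ether is in place. Commercial ethyl 2-(hydroxymethyl)prop-2-enoate, a non-enolisable primary alcohol, is added to 4 under iminium catalysis with the same (R)-diarylprolinol silyl ether to give ethyl 2-({[(1R)-1-(3,4-dimethoxyphenyl)-3-oxopropyl]oxy}methyl)prop-2-enoate F1. Lemieux–Johnson cleavage of the 1,1-disubstituted alkene (OsO4 cat., NaIO4, 2,6-lutidine, dioxane–H2O) should give ethyl 3-{[(1R)-1-(3,4-dimethoxyphenyl)-3-oxopropyl]oxy}-2-oxopropanoate F2. Amine-catalysed intramolecular aldol addition (pyrrolidine, AcOH) followed by MsCl/Et3N then leads through 5 and 6 to 7.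

Step 4. Hydrogen may add with poor facial selectivity, the C3=C4 bond may migrate under the iridium hydride, or the allylic/benzylic C2–O1 bond may be cleaved. Fallback (sets out from 8, comes back at 10): 8 is first lactonised (TsOH cat., toluene, 50 °C) to the fused butenolide (4S)-4-(3,4-dimethoxyphenyl)-4,6-dihydro-1H,3H-furo[3,4-c]furan-1-one F3. Conjugate reduction (NaBH4, NiCl2·6H2O, MeOH, 0 °C) should then deliver hydrogen to C3 anti to the aryl group, and the bicyclic frame allows only cis-fused protonation at C4, giving 10.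

Step 5. A second aryllithium may add if the tetrahedral alkoxide collapses early, and C4 may epimerise by enolisation of the released ketone in basic medium. Fallback (sets out from 10, comes back at 14): the lactone is opened with MeNH(OMe)·HCl/AlMe3 to (3R,4R,5R)-5-(3,4-dimethoxyphenyl)-4-(hydroxymethyl)-N-methoxy-N-methyloxolane-3-carboxamide F4. This is silylated at once (TBSCl, imidazole) to (3R,4R,5R)-4-{[(tert-butyldimethylsilyl)oxy]methyl}-5-(3,4-dimethoxyphenyl)-N-methoxy-N-methyloxolane-3-carboxamide F5. The arylmagnesium bromide made from 11 and Mg (THF, 0 °C) should add once to give [(3R,4R,5R)-4-{[(tert-butyldimethylsilyl)oxy]methyl}-5-(3,4-dimethoxyphenyl)oxolan-3-yl](3,4,5-trimethoxyphenyl)methanone F6, and buffered desilylation (TBAF, AcOH, THF) gives 14.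

Further compounds

F1 | step 2 | ethyl 2-({[(1R)-1-(3,4-dimethoxyphenyl)-3-oxopropyl]oxy}methyl)prop-2-enoate | COc1ccc([C@@H](CC=O)OCC(=C)C(=O)OCC)cc1OC
F2 | step 2 | ethyl 3-{[(1R)-1-(3,4-dimethoxyphenyl)-3-oxopropyl]oxy}-2-oxopropanoate | COc1ccc([C@@H](CC=O)OCC(=O)C(=O)OCC)cc1OC
F3 | step 4 | (4S)-4-(3,4-dimethoxyphenyl)-4,6-dihydro-1H,3H-furo[3,4-c]furan-1-one | COc1ccc([C@@H]2OCC3=C2COC3=O)cc1OC
F4 | step 5 | (3R,4R,5R)-5-(3,4-dimethoxyphenyl)-4-(hydroxymethyl)-N-methoxy-N-methyloxolane-3-carboxamide | COc1ccc([C@@H]2OC[C@H](C(=O)N(C)OC)[C@@H]2CO)cc1OC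
F5 | step 5 | (3R,4R,5R)-4-{[(tert-butyldimethylsilyl)oxy]methyl}-5-(3,4-dimethoxyphenyl)-N-methoxy-N-methyloxolane-3-carboxamide | COc1ccc([C@@H]2OC[C@H](C(=O)N(C)OC)[C@@H]2CO[Si](C)(C)C(C)(C)C)cc1OC
F6 | step 5 | [(3R,4R,5R)-4-{[(tert-butyldimethylsilyl)oxy]methyl}-5-(3,4-dimethoxyphenyl)oxolan-3-yl](3,4,5-trimethoxyphenyl)methanone | COc1ccc([C@@H]2OC[C@H](C(=O)c3cc(OC)c(OC)c(OC)c3)[C@@H]2CO[Si](C)(C)C(C)(C)C)cc1OC
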